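**Strategy.** The route rests on disconnecting the tetrasubstituted ring alkene C3=C4 of the cyclohexene, the bond between the carbon that bears the heptenyl chain and the carbon that bears CH2OH. These two atoms and the first alkene of the side chain form a 1-alkenylcyclohexene diene, the product pattern of exo enyne metathesis. One operation closes the carbocycle from an acyclic 1,7-enyne, creates the diene and, by cross-metathesis with hept-1-ene in the same flask, completes the (E)-heptenyl chain. The precursor is a terminal alkyne tethered to the exocyclic methylene of an acetonide; its four stereocentres come from two organocatalytic aldol reactions, and the acetonide later unveils CH2OH and the C5 hydroxyl.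

Key step: step 7

Ring numbering used below: C1 carries the butenoic acid chain, C2 is the carbinol next to C3 (heptenyl), C4 carries CH2OH, C5 and C6 are the cis-diol carbons.
The metathesis catalyst of steps 1 and 7 is the second-generation Hoveyda–Grubbs catalyst, dichloro(1,3-dimesitylimidazolidin-2-ylidene)(2-isopropoxybenzylidene)ruthenium.
Assumption: the diarylprolinol catalyst of step 2 is taken to react through a proline-type hydrogen-bonded enamine transition state, so that its (R)-enantiomer gives the (5R,6S)-anti aldol; if the sense proves opposite, the (S)-catalyst is used.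

**Step 1**
Reactants: 1 pent-4-enal + 2 methyl methacrylate
Product: 3 methyl (E)-2-methyl-6-oxohex-2-enoate
Conditions: second-generation Hoveyda–Grubbs catalyst (2 mol %), methyl methacrylate (5 equiv), CH2Cl2, 40 °C
Reagents that add atoms: none
Why: Olefin cross-metathesis of a terminal alkene with an excess of the 1,1-disubstituted, electron-poor methacrylate should favour the cross product over homodimers and give the thermodynamically preferred (E)-trisubstituted enoate, the aldehyde being tolerated by the ruthenium carbene.

**Step 2**
Reactants: 3 methyl (E)-2-methyl-6-oxohex-2-enoate + 4 3-(trimethylsilyl)prop-2-ynal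
Product: 5 methyl (2E,5R,6S)-5-formyl-6-hydroxy-2-methyl-8-(trimethylsilyl)oct-2-en-7-ynoate
Conditions: (R)-α,α-bis[3,5-bis(trifluoromethyl)phenyl]pyrrolidin-2-ylmethanol (10 mol %), 1,4-dioxane, H2O (3 equiv), 23 °C; crude product taken on at once
Reagents that add atoms: none
Why: Amine-catalysed direct cross-aldol reaction through the enamine of 3, in which the non-enolisable and more electrophilic ynal can only act as acceptor and the hydroxyl group of the catalyst hydrogen-bonds the acceptor in a proline-type transition state, so that the (R)-catalyst should set ring C1 (R) and ring C2 (S) in the anti relationship.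

**Step 3**
Reactants: 5 methyl (2E,5R,6S)-5-formyl-6-hydroxy-2-methyl-8-(trimethylsilyl)oct-2-en-7-ynoate
Product: 6 methyl (2E,5R,6S)-5-formyl-2-methyl-6-(triethylsilyloxy)-8-(trimethylsilyl)oct-2-en-7-ynoate
Conditions: Et3SiOTf, 2,6-lutidine, CH2Cl2, −78 °C
Reagents that add atoms: triethylsilyl trifluoromethanesulfonate, CC[Si](CC)(CC)OS(=O)(=O)C(F)(F)F
Why: Silylation of the secondary propargylic alcohol with a silyl triflate and a hindered base at −78 °C should be faster than enolisation or β-elimination of the aldehyde, so both stereocentres are carried through unchanged.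

**Step 4**
Reactants: 6 silyl-protected aldehyde + 7 2,2-dimethyl-1,3-dioxan-5-one
Product: 8 anti aldol adduct (dioxanone β-hydroxy ketone)
Conditions: (S)-proline (30 mol %), DMF, 4 °C
Reagents that add atoms: none
Why: Proline-catalysed direct aldol reaction of the dioxanone through its ring-locked (E)-enamine and a hydrogen-bonded chair-like transition state, which with (S)-proline should give the anti aldol and set ring C5 (the dioxanone carbon) and ring C6 (the carbinol) as in the target, in the sense that the Felkin–Anh preference of the α-branched, 2,3-anti β-silyloxy aldehyde reinforces.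

**Step 5**
Reactants: 8 anti aldol adduct
Product: 9 bis(triethylsilyl) ether ketone
Conditions: Et3SiOTf, 2,6-lutidine, CH2Cl2, −78 °C
Reagents that add atoms: triethylsilyl trifluoromethanesulfonate, CC[Si](CC)(CC)OS(=O)(=O)C(F)(F)F
Why: Silylation of the hindered secondary alcohol with the silyl triflate at low temperature should outpace silyl enol ether formation at the ketone and blocks retro-aldol cleavage in the next step.

**Step 6**
Reactants: 9 bis(triethylsilyl) ether ketone
Product: 11 terminal-alkyne enyne with 5-methylidene-1,3-dioxane, via silylated methylidene compound 10 (not isolated)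
Conditions: Ph3PCH3Br, KN(SiMe3)2, THF, −78 to 0 °C; then MeOH, K2CO3 (0.3 equiv), 23 °C
Reagents that add atoms: methyltriphenylphosphonium bromide, C[P+](c1ccccc1)(c1ccccc1)c1ccccc1.[Br-]
Why: Wittig methylenation of the electrophilic α,α'-dioxygenated ketone with the small non-stabilised ylide should be faster than enolisation or attack at the hindered conjugated ester, and methoxide formed on adding methanol then removes the alkynyl trimethylsilyl group (protodesilylation) without touching the triethylsilyl ethers.

**Step 7**
Reactants: 11 terminal-alkyne enyne + 12 hept-1-ene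
Product: 14 bicyclic (E)-heptenyl diene methyl ester, via vinyl diene 13 (not isolated)
Conditions: second-generation Hoveyda–Grubbs catalyst (10 mol %), ethylene (1 atm), toluene (0.005 M), 80 °C; then argon purge, hept-1-ene (10 equiv), 40 °C
Reagents that add atoms: none
Why: Under ethylene the ruthenium methylidene adds to the terminal alkyne with the usual regiochemistry (carbene carbon to the terminal CH), and the 1,1-disubstituted vinylcarbene so formed undergoes [2+2] cycloaddition and cycloreversion with the tethered 5-methylidene group of the dioxane, which closes the six-membered carbocycle in the exo mode, makes the tetrasubstituted ring alkene and leaves a vinyl group on the former alkyne carbon (13). The closest known reaction type is ring-closing enyne metathesis of enynes that carry a 1,1-disubstituted alkene under ethylene, followed in the same flask by cross-metathesis of a 2-substituted 1,3-diene with a terminal alkene. No stereocentre is formed; the only new stereo element, the (E) geometry of the heptenyl alkene, should be set thermodynamically because cross-metathesis at the terminal vinyl group is reversible and the (E)-diene is the more stable isomer. The step needs exo over endo closure, which the six- against seven-membered ring size and the regiochemistry of carbene addition to a terminal alkyne should secure. It also needs chemoselectivity among four alkenes: the trisubstituted, electron-poor enoate and the new tetrasubstituted ring alkene are inert to the catalyst, so only the vinyl group can exchange with hept-1-ene.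

**Step 8**
Reactants: 14 bicyclic (E)-heptenyl diene methyl ester
Product: 15 bicyclic (E)-heptenyl diene carboxylic acid
Conditions: LiOH·H2O, THF/MeOH/H2O, 40 °C; then 1 M HCl to pH 4, 0 °C
Reagents that add atoms: lithium hydroxide, [Li+].[OH-]
Why: Saponification of the methyl ester by hydroxide (acyl substitution), which the hindered secondary silyl ethers, the acetonide and the diene should survive, followed by mild acidification to the free acid.

**Step 9**
Reactants: 15 bicyclic (E)-heptenyl diene carboxylic acid
Product: 16 pestallic acid P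
Conditions: AcOH/THF/H2O (3:1:1), 40 °C
Reagents that add atoms: none
Why: Mild aqueous acetic acid should hydrolyse the two triethylsilyl ethers and the 1,3-dioxane acetonide (acetal hydrolysis) without ionising the allylic alcohols of the diene, and no stereocentre is touched.

**Compound list**

1 | pent-4-enal | C=CCCC=O | starting material
2 | methyl methacrylate | C=C(C)C(=O)OC | starting material
3 | methyl (E)-2-methyl-6-oxohex-2-enoate | O=CCC/C=C(\C)C(=O)OC | intermediate
4 | 3-(trimethylsilyl)prop-2-ynal | C[Si](C)(C)C#CC=O | starting material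
5 | methyl (2E,5R,6S)-5-formyl-6-hydroxy-2-methyl-8-(trimethylsilyl)oct-2-en-7-ynoate | O=C[C@H](C/C=C(\C)C(=O)OC)[C@H](O)C#C[Si](C)(C)C | intermediate
6 | methyl (2E,5R,6S)-5-formyl-2-methyl-6-(triethylsilyloxy)-8-(trimethylsilyl)oct-2-en-7-ynoate | O=C[C@H](C/C=C(\C)C(=O)OC)[C@H](O[Si](CC)(CC)CC)C#C[Si](C)(C)C | intermediate
7 | 2,2-dimethyl-1,3-dioxan-5-one | CC1(C)OCC(=O)CO1 | starting material
8 | methyl (2E,5S,6S)-5-[(S)-[(4S)-2,2-dimethyl-5-oxo-1,3-dioxan-4-yl](hydroxy)methyl]-2-methyl-6-(triethylsilyloxy)-8-(trimethylsilyl)oct-2-en-7-ynoate | CC1(C)OCC(=O)[C@@H](O1)[C@@H](O)[C@H](C/C=C(\C)C(=O)OC)[C@H](O[Si](CC)(CC)CC)C#C[Si](C)(C)C | intermediate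
9 | methyl (2E,5R,6S)-5-[(S)-[(4S)-2,2-dimethyl-5-oxo-1,3-dioxan-4-yl](triethylsilyloxy)methyl]-2-methyl-6-(triethylsilyloxy)-8-(trimethylsilyl)oct-2-en-7-ynoate | CC1(C)OCC(=O)[C@@H](O1)[C@@H](O[Si](CC)(CC)CC)[C@H](C/C=C(\C)C(=O)OC)[C@H](O[Si](CC)(CC)CC)C#C[Si](C)(C)C | intermediate
10 | methyl (2E,5R,6S)-5-[(S)-[(4R)-2,2-dimethyl-5-methylidene-1,3-dioxan-4-yl](triethylsilyloxy)methyl]-2-methyl-6-(triethylsilyloxy)-8-(trimethylsilyl)oct-2-en-7-ynoate | CC1(C)OCC(=C)[C@@H](O1)[C@@H](O[Si](CC)(CC)CC)[C@H](C/C=C(\C)C(=O)OC)[C@H](O[Si](CC)(CC)CC)C#C[Si](C)(C)C | intermediate (not isolated)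
11 | methyl (2E,5R,6S)-5-[(S)-[(4R)-2,2-dimethyl-5-methylidene-1,3-dioxan-4-yl](triethylsilyloxy)methyl]-2-methyl-6-(triethylsilyloxy)oct-2-en-7-ynoate | CC1(C)OCC(=C)[C@@H](O1)[C@@H](O[Si](CC)(CC)CC)[C@H](C/C=C(\C)C(=O)OC)[C@H](O[Si](CC)(CC)CC)C#C | intermediate
12 | hept-1-ene | C=CCCCCC | starting material
13 | methyl (E)-4-[(6S,7R,8S,8aR)-5-ethenyl-2,2-dimethyl-6,8-bis(triethylsilyloxy)-6,7,8,8a-tetrahydro-4H-benzo[d][1,3]dioxin-7-yl]-2-methylbut-2-enoate | C=CC1=C(COC(C)(C)O2)[C@@H]2[C@@H](O[Si](CC)(CC)CC)[C@H](C/C=C(\C)C(=O)OC)[C@@H]1O[Si](CC)(CC)CC | intermediate (not isolated)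
14 | methyl (E)-4-[(6S,7R,8S,8aR)-5-[(E)-hept-1-en-1-yl]-2,2-dimethyl-6,8-bis(triethylsilyloxy)-6,7,8,8a-tetrahydro-4H-benzo[d][1,3]dioxin-7-yl]-2-methylbut-2-enoate | CCCCC/C=C/C1=C(COC(C)(C)O2)[C@@H]2[C@@H](O[Si](CC)(CC)CC)[C@H](C/C=C(\C)C(=O)OC)[C@@H]1O[Si](CC)(CC)CC | intermediate
15 | (E)-4-[(6S,7R,8S,8aR)-5-[(E)-hept-1-en-1-yl]-2,2-dimethyl-6,8-bis(triethylsilyloxy)-6,7,8,8a-tetrahydro-4H-benzo[d][1,3]dioxin-7-yl]-2-methylbut-2-enoic acid | CCCCC/C=C/C1=C(COC(C)(C)O2)[C@@H]2[C@@H](O[Si](CC)(CC)CC)[C@H](C/C=C(\C)C(=O)O)[C@@H]1O[Si](CC)(CC)CC | intermediate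
16 | pestallic acid P, (E)-4-[(1R,2S,5R,6S)-3-[(E)-hept-1-en-1-yl]-2,5,6-trihydroxy-4-(hydroxymethyl)cyclohex-3-en-1-yl]-2-methylbut-2-enoic acid | CCCCC/C=C/C1=C(CO)[C@@H](O)[C@@H](O)[C@H](C/C=C(\C)C(=O)O)[C@@H]1O | target

**Step count and risks**

Total step count: 9. Longest linear sequence: 9 steps (from pent-4-enal).

Steps most likely to fail:

Step 7. Closure of the vinylcarbene onto the hindered 1,1-disubstituted alkene may be slower than oligomerisation of the alkyne, closure in the endo sense or trapping of the carbene by ethylene, and the cross-metathesis may stop at partial conversion or leave a mixture of alkene geometries. The fallback is a relay enyne metathesis that sets out from ketone 9. Wittig reaction of 9 with the ylide from (hex-5-en-1-yl)triphenylphosphonium bromide and KN(SiMe3)2 should give the silylated relay trienyne F1, and methanol with K2CO3 in the same flask the terminal-alkyne relay trienyne F2. With the second-generation Hoveyda–Grubbs catalyst and hept-1-ene, ruthenium is loaded at the terminal alkene of the tether, expels cyclopentene and is thereby placed on the hindered carbon. That carbene inserts the alkyne irreversibly (ene-then-yne order), closing the same ring bond, and the resulting alkylidene is released by hept-1-ene as the heptenyl diene. The fallback comes back to the route at 14.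

Step 4. Addition to the hindered aldehyde may be slow, and over the long reaction time the aldehyde may lose its silyloxy group by β-elimination or epimerise at the α-carbon through its own enamine. The fallback is a stoichiometric boron aldol reaction that sets out from 6 and 7. Dioxanone 7 is converted with (c-C6H11)2BCl and Et3N at −78 °C into the dicyclohexylboron enolate F3, whose ring enforces the (E)-enolate and hence the anti aldol through a closed six-membered transition state, while Felkin–Anh control by the aldehyde fixes the face. Addition to 6 gives the boron aldolate F4, and work-up with pH 7 buffer and methanol frees the aldol. The fallback comes back to the route at 8.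

Step 6. The basic ylide may enolise the ketone, with epimerisation at C4 of the dioxanone or β-elimination of the neighbouring silyloxy group. The fallback is a Peterson olefination that sets out from 9. The weakly basic organocerium reagent from Me3SiCH2MgCl and CeCl3 (THF, −78 °C) should add to the ketone to give the β-hydroxysilane F5 (epimers at the new carbinol are of no consequence), and KH in THF should then eliminate silanolate to the methylidene compound. The fallback comes back to the route at 10, which is desilylated to 11 with K2CO3 in methanol as in step 6.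

**Further compounds**

F1 | step 7 | methyl (2E,5R,6S)-5-[(S)-[(4R)-5-(hex-5-en-1-ylidene)-2,2-dimethyl-1,3-dioxan-4-yl](triethylsilyloxy)methyl]-2-methyl-6-(triethylsilyloxy)-8-(trimethylsilyl)oct-2-en-7-ynoate, either geometry at the new alkene | CC1(C)OCC(=CCCCC=C)[C@@H](O1)[C@@H](O[Si](CC)(CC)CC)[C@H](C/C=C(\C)C(=O)OC)[C@H](O[Si](CC)(CC)CC)C#C[Si](C)(C)C
F2 | step 7 | methyl (2E,5R,6S)-5-[(S)-[(4R)-5-(hex-5-en-1-ylidene)-2,2-dimethyl-1,3-dioxan-4-yl](triethylsilyloxy)methyl]-2-methyl-6-(triethylsilyloxy)oct-2-en-7-ynoate, either geometry at the new alkene | CC1(C)OCC(=CCCCC=C)[C@@H](O1)[C@@H](O[Si](CC)(CC)CC)[C@H](C/C=C(\C)C(=O)OC)[C@H](O[Si](CC)(CC)CC)C#C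
F3 | step 4 | 2,2-dimethyl-4H-1,3-dioxin-5-yl dicyclohexylborinate (boron enolate of 7) | CC1(C)OCC(OB(C2CCCCC2)C2CCCCC2)=CO1
F4 | step 4 | O-dicyclohexylboryl aldolate of 8, methyl (2E,5S,6S)-5-[(S)-(dicyclohexylboranyloxy)[(4S)-2,2-dimethyl-5-oxo-1,3-dioxan-4-yl]methyl]-2-methyl-6-(triethylsilyloxy)-8-(trimethylsilyl)oct-2-en-7-ynoate | CC1(C)OCC(=O)[C@@H](O1)[C@@H](OB(C2CCCCC2)C2CCCCC2)[C@H](C/C=C(\C)C(=O)OC)[C@H](O[Si](CC)(CC)CC)C#C[Si](C)(C)C
F5 | step 6 | methyl (2E,5R,6S)-5-[(S)-[(4S)-5-hydroxy-2,2-dimethyl-5-[(trimethylsilyl)methyl]-1,3-dioxan-4-yl](triethylsilyloxy)methyl]-2-methyl-6-(triethylsilyloxy)-8-(trimethylsilyl)oct-2-en-7-ynoate, epimers at C5 of the dioxane | CC1(C)OCC(O)(C[Si](C)(C)C)[C@@H](O1)[C@@H](O[Si](CC)(CC)CC)[C@H](C/C=C(\C)C(=O)OC)[C@H](O[Si](CC)(CC)CC)C#C[Si](C)(C)C
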